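Bilobetin is disconnected inside ring A of unit 2 (the flavone bearing the 4-hydroxyphenyl group), not at the crowded C3'–C8'' biaryl bond. The feature used is that C8 of this pentasubstituted ring holds ring B of unit 1 between two oxygenated carbons, C8a (O1) and C7. One thermal Danheiser benzannulation joins 3-isopropoxycyclobutenone to a triisopropylsiloxyalkyne that already carries ring B (methoxy group in place, aldehyde masked as dioxolane). It forms C8–C8a, C6–C7 and C4a–C8a and leaves the oxygens at C8a, C7 and C5 as free hydroxyl, silyl ether and isopropyl ether. Both pyranone rings then arise from chalcones, closed in a single oxidation.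

Key step: step 4

Remark: unit 1 is the flavone whose ring B bears the methoxy group and unit 2 the flavone with the 4-hydroxyphenyl group; from step 4 on the carbons of the new benzene ring carry the flavone numbering of unit 2; the biaryl axis is taken as configurationally labile, since the target SMILES shows no stereo element; the four starting materials are taken as purchasable.

Step 1
Reactants: 1 methyl 5-formyl-2-methoxybenzoate
Product: 2 methyl 5-(1,3-dioxolan-2-yl)-2-methoxybenzoate
Conditions: ethylene glycol, cat. p-TsOH, toluene, reflux (Dean–Stark)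
Reagents that add atoms: ethylene glycol, OCCO
Why: Acid-catalysed acetalisation under azeotropic water removal masks the aldehyde, so that the ester is the only electrophile left for the organolithium chemistry of step 2.

Step 2
Reactants: 2 methyl 5-(1,3-dioxolan-2-yl)-2-methoxybenzoate
Product: 5 {[5-(1,3-dioxolan-2-yl)-2-methoxyphenyl]ethynyloxy}triisopropylsilane, via lithium dibromoenolate 3 (not isolated), via lithium ynolate 4 (not isolated)
Conditions: CH2Br2, lithium 2,2,6,6-tetramethylpiperidide (LiTMP, 2.2 equiv), THF, −78 °C; n-BuLi, −78 → 0 °C; TIPSOTf, −78 → 0 °C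
Reagents that add atoms: dibromomethane, BrCBr; triisopropylsilyl trifluoromethanesulfonate, CC(C)[Si](C(C)C)(C(C)C)OS(=O)(=O)C(F)(F)F
Why: Kowalski ester homologation halted at the ynolate stage: LiCHBr2 acylates on the ester, a second equivalent of amide base gives dibromoenolate 3, bromine–lithium exchange sets off the 1,2-aryl shift to ynolate 4, and the bulky silyl triflate is taken up at oxygen rather than at carbon, while acetal and aryl methyl ether tolerate the cold bases.

Step 3
Reactants: 6 3-ethoxycyclobut-2-en-1-one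
Product: 7 3-isopropoxycyclobut-2-en-1-one
Conditions: i-PrOH (solvent, large excess), cat. p-TsOH, 35 °C, EtOH stripped off with i-PrOH under reduced pressure; NaHCO3
Reagents that add atoms: propan-2-ol, CC(C)O
Why: Vinylogous transesterification by addition–elimination at C3 of the protonated enone, driven by the large excess of isopropanol and run far below the temperature of ring opening, so that no ketene can be trapped by the alcohol.

Step 4
Reactants: 5 {[5-(1,3-dioxolan-2-yl)-2-methoxyphenyl]ethynyloxy}triisopropylsilane; 7 3-isopropoxycyclobut-2-en-1-one (1.3 equiv)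
Product: 12 2-[5-(1,3-dioxolan-2-yl)-2-methoxyphenyl]-5-isopropoxy-3-(triisopropylsilyloxy)phenol, via vinylketene 8 (not isolated), via vinylcyclobutenone 9 (not isolated), via dienylketene 10 (not isolated), via cyclohexadienone 11 (not isolated)
Conditions: toluene (0.4 M), argon, sealed tube, 80 °C, then 110 °C
Reagents that add atoms: none
Why: Known Danheiser benzannulation of a cyclobutenone with a siloxyalkyne: conrotatory four-electron opening of 7 breaks its C1–C4 bond and gives (1-isopropoxyvinyl)ketene 8, whose alkoxy group sits on the vinyl carbon bonded to the ketene, and C1, C2, C3 and C4 of 7 become C8a, C6, C5 and C4a. Ketene 8 adds [2+2] to the electron-rich triple bond of 5 and forms C8–C8a and C6–C7 in racemic vinylcyclobutenone 9, which opens again at the old ketene bond C8a–C6 to dienylketene 10. Ring A is closed by disrotatory six-electron electrocyclisation of 10, which forms C4a–C8a, and dienone 11 tautomerises to phenol 12. No stereocentre survives, because the one of 9 is erased in its ring opening. The selectivity needed is the orientation of the [2+2] step, and it is secured by the polarisation of the ynol ether: the aryl-bearing carbon, β to the siloxy oxygen, is the nucleophilic end and attacks the ketene carbonyl carbon, so the new hydroxyl ends at C8a beside the aryl group and the isopropoxy group at C5 para to it. The medium is neutral, so acetal, silyl ether and alkyl ethers persist, and the ortho aryl group shields the phenol from acylation by surplus ketene.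

Step 5
Reactants: 12 2-[5-(1,3-dioxolan-2-yl)-2-methoxyphenyl]-5-isopropoxy-3-(triisopropylsilyloxy)phenol
Product: 13 {2-[5-(1,3-dioxolan-2-yl)-2-methoxyphenyl]-5-isopropoxy-3-(methoxymethoxy)phenoxy}triisopropylsilane
Conditions: MOMCl, i-Pr2NEt, CH2Cl2, 0 °C → rt
Reagents that add atoms: chloromethyl methyl ether, COCCl
Why: Williamson-type O-alkylation of the only free hydroxyl gives a MOM ether that directs the lithiation of step 6 and later leaves together with the dioxolane, this base-only path to the acyl group being preferred because Lewis-acid Fries conditions would attack acetal, silyl ether and isopropyl ether.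

Step 6
Reactants: 13 {2-[5-(1,3-dioxolan-2-yl)-2-methoxyphenyl]-5-isopropoxy-3-(methoxymethoxy)phenoxy}triisopropylsilane
Product: 15 1-{3-[5-(1,3-dioxolan-2-yl)-2-methoxyphenyl]-6-isopropoxy-2-(methoxymethoxy)-4-(triisopropylsilyloxy)phenyl}ethan-1-one, via aryllithium 14 (not isolated)
Conditions: n-BuLi (1.1 equiv), TMEDA, THF, −40 → 0 °C; MeC(O)N(OMe)Me, −78 → 0 °C; then water
Reagents that add atoms: N-methoxy-N-methylacetamide, CC(=O)N(C)OC
Why: Directed ortho-metalation followed by Weinreb ketone synthesis: C4a–H lies between the chelating MOM ether and the isopropoxy group and is lithiated first, C6–H is screened by the bulky non-coordinating silyl ether, and the chelated tetrahedral adduct stops the addition at the ketone.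

Step 7
Reactants: 15 1-{3-[5-(1,3-dioxolan-2-yl)-2-methoxyphenyl]-6-isopropoxy-2-(methoxymethoxy)-4-(triisopropylsilyloxy)phenyl}ethan-1-one
Product: 17 1-{3-[5-(1,3-dioxolan-2-yl)-2-methoxyphenyl]-4,6-diisopropoxy-2-(methoxymethoxy)phenyl}ethan-1-one, via cesium phenoxide 16 (not isolated)
Conditions: CsF, 2-bromopropane (excess), DMF, rt → 60 °C
Reagents that add atoms: 2-bromopropane, CC(C)Br
Why: Fluoride cleaves the aryl silyl ether readily because phenoxide 16 is para to the acetyl group, and Williamson etherification in the same flask replaces the alkali-labile silyl group by the ether used everywhere else before the hydroxide-mediated condensations.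

Step 8
Reactants: 17 1-{3-[5-(1,3-dioxolan-2-yl)-2-methoxyphenyl]-4,6-diisopropoxy-2-(methoxymethoxy)phenyl}ethan-1-one; 18 4-isopropoxybenzaldehyde
Product: 19 (E)-1-{3-[5-(1,3-dioxolan-2-yl)-2-methoxyphenyl]-4,6-diisopropoxy-2-(methoxymethoxy)phenyl}-3-(4-isopropoxyphenyl)prop-2-en-1-one
Conditions: KOH (50% aq), EtOH, rt
Reagents that add atoms: none
Why: Claisen–Schmidt condensation in which only 17 can enolise and only 18 is an aldehyde, E1cB loss of water gives the conjugated (E)-enone under thermodynamic control, and MOM ether, dioxolane and isopropyl ethers are inert to alkali.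

Step 9
Reactants: 19 (E)-1-{3-[5-(1,3-dioxolan-2-yl)-2-methoxyphenyl]-4,6-diisopropoxy-2-(methoxymethoxy)phenyl}-3-(4-isopropoxyphenyl)prop-2-en-1-one
Product: 20 3-{2-hydroxy-4,6-diisopropoxy-3-[(E)-3-(4-isopropoxyphenyl)acryloyl]phenyl}-4-methoxybenzaldehyde
Conditions: 2 M aq HCl, THF, 50 °C
Reagents that add atoms: water, O
Why: Aqueous acid hydrolyses both acetal-type groups in one operation and spares aryl isopropyl and methyl ethers, and any flavanone formed by reversible oxa-Michael closure reopens in the alkali of step 11 or is oxidised to the same flavone in step 12.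

Step 10
Reactants: 21 2,4,6-trihydroxyacetophenone
Product: 22 1-(2-hydroxy-4,6-diisopropoxyphenyl)ethan-1-one
Conditions: 2-bromopropane (2.2 equiv), K2CO3, DMF, 60 °C
Reagents that add atoms: 2-bromopropane, CC(C)Br
Why: Williamson etherification limited to two equivalents of halide: after the para and one ortho hydroxyl have reacted, the last hydroxyl is locked in a hydrogen bond to the ketone and stays free.

Step 11
Reactants: 20 3-{2-hydroxy-4,6-diisopropoxy-3-[(E)-3-(4-isopropoxyphenyl)acryloyl]phenyl}-4-methoxybenzaldehyde; 22 1-(2-hydroxy-4,6-diisopropoxyphenyl)ethan-1-one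
Product: 23 (E)-1-(2-hydroxy-4,6-diisopropoxyphenyl)-3-(3-{2-hydroxy-4,6-diisopropoxy-3-[(E)-3-(4-isopropoxyphenyl)acryloyl]phenyl}-4-methoxyphenyl)prop-2-en-1-one
Conditions: KOH (50% aq), EtOH, rt; then dilute HCl
Reagents that add atoms: none
Why: Second Claisen–Schmidt condensation, in which 20 offers the only aldehyde and 22 the only enolisable methyl ketone, while the enone already present is deactivated towards Michael addition by its ortho phenoxide and its 4-alkoxyphenyl donor, and the new double bond is again (E) by thermodynamic control.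

Step 12
Reactants: 23 (E)-1-(2-hydroxy-4,6-diisopropoxyphenyl)-3-(3-{2-hydroxy-4,6-diisopropoxy-3-[(E)-3-(4-isopropoxyphenyl)acryloyl]phenyl}-4-methoxyphenyl)prop-2-en-1-one
Product: 24 8-[5-(5,7-diisopropoxy-4-oxo-4H-chromen-2-yl)-2-methoxyphenyl]-5,7-diisopropoxy-2-(4-isopropoxyphenyl)-4H-chromen-4-one
Conditions: I2 (20 mol %), DMSO, 130 °C; aq Na2S2O3 wash
Reagents that add atoms: none
Why: Iodine-catalysed oxidative cyclisation of 2'-hydroxychalcones in DMSO (oxa-Michael closure, α-iodination, loss of HI, re-oxidation of HI by DMSO) acts on both enones at once, and since each ketone has a single free ortho hydroxyl, that of unit 2 at C8a beside the aryl group, only the 8-aryl flavone and the 5,7-dialkoxyflavone can form.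

Step 13
Reactants: 24 8-[5-(5,7-diisopropoxy-4-oxo-4H-chromen-2-yl)-2-methoxyphenyl]-5,7-diisopropoxy-2-(4-isopropoxyphenyl)-4H-chromen-4-one
Product: 25 bilobetin
Conditions: BCl3 (excess, 1 M in CH2Cl2), CH2Cl2, −78 → 0 °C; then MeOH, water
Reagents that add atoms: none
Why: BCl3-mediated dealkylation removes secondary isopropyl ethers, those at both C5 positions with chelation help from C4=O, much faster than an unchelated aryl methyl ether, so the 4'-methoxy group stays, and the low temperature avoids acid-induced opening of the pyranone and thus Wessely–Moser migration from C8 to C6.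

Compound list
1 | methyl 5-formyl-2-methoxybenzoate | COC(=O)c1cc(C=O)ccc1OC | starting material
2 | methyl 5-(1,3-dioxolan-2-yl)-2-methoxybenzoate | COC(=O)c1cc(C2OCCO2)ccc1OC | intermediate
3 | lithium 2,2-dibromo-1-[5-(1,3-dioxolan-2-yl)-2-methoxyphenyl]ethen-1-olate (lithium dibromoenolate) | [Li+].[O-]C(=C(Br)Br)c1cc(C2OCCO2)ccc1OC | intermediate
4 | lithium 2-[5-(1,3-dioxolan-2-yl)-2-methoxyphenyl]ethyn-1-olate (lithium ynolate) | [Li+].[O-]C#Cc1cc(C2OCCO2)ccc1OC | intermediate
5 | {[5-(1,3-dioxolan-2-yl)-2-methoxyphenyl]ethynyloxy}triisopropylsilane | COc1ccc(cc1C#CO[Si](C(C)C)(C(C)C)C(C)C)C1OCCO1 | intermediate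
6 | 3-ethoxycyclobut-2-en-1-one | CCOC1=CC(=O)C1 | starting material
7 | 3-isopropoxycyclobut-2-en-1-one | CC(C)OC1=CC(=O)C1 | intermediate
8 | 3-isopropoxybuta-1,3-dien-1-one, the (1-isopropoxyvinyl)ketene | CC(C)OC(=C)C=C=O | intermediate
9 | racemic 2-[5-(1,3-dioxolan-2-yl)-2-methoxyphenyl]-4-(1-isopropoxyvinyl)-3-(triisopropylsilyloxy)cyclobut-2-en-1-one | COc1ccc(cc1C1=C(O[Si](C(C)C)(C(C)C)C(C)C)C(C(=C)OC(C)C)C1=O)C1OCCO1 | intermediate
10 | 2-[5-(1,3-dioxolan-2-yl)-2-methoxyphenyl]-5-isopropoxy-3-(triisopropylsilyloxy)hexa-1,3,5-trien-1-one, ketene carbon C2 and isopropoxyvinyl group cis on the C3=C4 bond | COc1ccc(cc1C(=C=O)/C(O[Si](C(C)C)(C(C)C)C(C)C)=C\C(=C)OC(C)C)C1OCCO1 | intermediate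
11 | 2-[5-(1,3-dioxolan-2-yl)-2-methoxyphenyl]-5-isopropoxy-3-(triisopropylsilyloxy)cyclohexa-2,4-dien-1-one | COc1ccc(cc1C1=C(O[Si](C(C)C)(C(C)C)C(C)C)C=C(OC(C)C)CC1=O)C1OCCO1 | intermediate
12 | 2-[5-(1,3-dioxolan-2-yl)-2-methoxyphenyl]-5-isopropoxy-3-(triisopropylsilyloxy)phenol | COc1ccc(cc1-c1c(O)cc(OC(C)C)cc1O[Si](C(C)C)(C(C)C)C(C)C)C1OCCO1 | intermediate
13 | {2-[5-(1,3-dioxolan-2-yl)-2-methoxyphenyl]-5-isopropoxy-3-(methoxymethoxy)phenoxy}triisopropylsilane | COCOc1cc(OC(C)C)cc(O[Si](C(C)C)(C(C)C)C(C)C)c1-c1cc(C2OCCO2)ccc1OC | intermediate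
14 | aryllithium of 13, lithium at C4a between the MOM ether and the isopropoxy group | [Li]c1c(OCOC)c(-c2cc(C3OCCO3)ccc2OC)c(O[Si](C(C)C)(C(C)C)C(C)C)cc1OC(C)C | intermediate
15 | 1-{3-[5-(1,3-dioxolan-2-yl)-2-methoxyphenyl]-6-isopropoxy-2-(methoxymethoxy)-4-(triisopropylsilyloxy)phenyl}ethan-1-one | CC(=O)c1c(OCOC)c(-c2cc(C3OCCO3)ccc2OC)c(O[Si](C(C)C)(C(C)C)C(C)C)cc1OC(C)C | intermediate
16 | cesium 4-acetyl-2-[5-(1,3-dioxolan-2-yl)-2-methoxyphenyl]-5-isopropoxy-3-(methoxymethoxy)phenoxide | CC(=O)c1c(OCOC)c(-c2cc(C3OCCO3)ccc2OC)c([O-])cc1OC(C)C.[Cs+] | intermediate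
17 | 1-{3-[5-(1,3-dioxolan-2-yl)-2-methoxyphenyl]-4,6-diisopropoxy-2-(methoxymethoxy)phenyl}ethan-1-one | CC(=O)c1c(OCOC)c(-c2cc(C3OCCO3)ccc2OC)c(OC(C)C)cc1OC(C)C | intermediate
18 | 4-isopropoxybenzaldehyde | CC(C)Oc1ccc(C=O)cc1 | starting material
19 | (E)-1-{3-[5-(1,3-dioxolan-2-yl)-2-methoxyphenyl]-4,6-diisopropoxy-2-(methoxymethoxy)phenyl}-3-(4-isopropoxyphenyl)prop-2-en-1-one | CC(C)Oc1ccc(/C=C/C(=O)c2c(OCOC)c(-c3cc(C4OCCO4)ccc3OC)c(OC(C)C)cc2OC(C)C)cc1 | intermediate
20 | 3-{2-hydroxy-4,6-diisopropoxy-3-[(E)-3-(4-isopropoxyphenyl)acryloyl]phenyl}-4-methoxybenzaldehyde | CC(C)Oc1ccc(/C=C/C(=O)c2c(O)c(-c3cc(C=O)ccc3OC)c(OC(C)C)cc2OC(C)C)cc1 | intermediate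
21 | 2,4,6-trihydroxyacetophenone | CC(=O)c1c(O)cc(O)cc1O | starting material
22 | 1-(2-hydroxy-4,6-diisopropoxyphenyl)ethan-1-one | CC(=O)c1c(O)cc(OC(C)C)cc1OC(C)C | intermediate
23 | (E)-1-(2-hydroxy-4,6-diisopropoxyphenyl)-3-(3-{2-hydroxy-4,6-diisopropoxy-3-[(E)-3-(4-isopropoxyphenyl)acryloyl]phenyl}-4-methoxyphenyl)prop-2-en-1-one (bis-chalcone) | CC(C)Oc1ccc(/C=C/C(=O)c2c(O)c(-c3cc(/C=C/C(=O)c4c(O)cc(OC(C)C)cc4OC(C)C)ccc3OC)c(OC(C)C)cc2OC(C)C)cc1 | intermediate
24 | 8-[5-(5,7-diisopropoxy-4-oxo-4H-chromen-2-yl)-2-methoxyphenyl]-5,7-diisopropoxy-2-(4-isopropoxyphenyl)-4H-chromen-4-one (penta-O-isopropylbilobetin) | COc1ccc(-c2cc(=O)c3c(OC(C)C)cc(OC(C)C)cc3o2)cc1-c1c(OC(C)C)cc(OC(C)C)c2c(=O)cc(-c3ccc(OC(C)C)cc3)oc12 | intermediate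
25 | bilobetin, 8-[5-(5,7-dihydroxy-4-oxo-4H-chromen-2-yl)-2-methoxyphenyl]-5,7-dihydroxy-2-(4-hydroxyphenyl)-4H-chromen-4-one | COc1ccc(-c2cc(=O)c3c(O)cc(O)cc3o2)cc1-c1c(O)cc(O)c2c(=O)cc(-c3ccc(O)cc3)oc12 | target

Total step count: 13. Longest linear sequence: 11 steps (1, 2, 4, 5, 6, 7, 8, 9, 11, 12, 13).

Steps most likely to fail

Step 4.
- **Risk:** Self-condensation of the vinylketene and slow thermal decay of the siloxyalkyne may outrun the [2+2] addition to the ortho-substituted aryl alkyne. Surplus ketene may also acylate the fresh phenol.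
- **Fallback:** Ring construction is given up and the biaryl bond is made by cross-coupling. The fallback sets out from 22 and comes back at 17.
- **Iodide partner:** Iodination of 22 ortho to its hydroxyl (N-iodosuccinimide, MeCN) should give 1-(2-hydroxy-3-iodo-4,6-diisopropoxyphenyl)ethan-1-one F1. MOMCl and NaH in DMF should then give 1-[3-iodo-4,6-diisopropoxy-2-(methoxymethoxy)phenyl]ethan-1-one F2.
- **Boron partner:** Commercial 3-bromo-4-methoxybenzaldehyde is acetalised to 2-(3-bromo-4-methoxyphenyl)-1,3-dioxolane F3. Miyaura borylation (B2pin2, PdCl2(dppf), KOAc, dioxane, 90 °C) then leads to 2-[4-methoxy-3-(4,4,5,5-tetramethyl-1,3,2-dioxaborolan-2-yl)phenyl]-1,3-dioxolane F4.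
- **Return:** Suzuki–Miyaura coupling of the two (Pd(OAc)2, SPhos, K3PO4, toluene/water, 100 °C) should give 17, so that steps 1 to 7 are bypassed.

Step 2.
- **Risk:** Metalation of the arene or of the acetal C–H by surplus alkyllithium during warming, incomplete aryl migration, and silylation at carbon instead of oxygen may erode the siloxyalkyne.
- **Fallback:** The same ynolate is reached by oxygenation of an acetylide with one equivalent of base. The fallback sets out from 2 and comes back at 5 by way of 4.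
- **To the alkyne:** LiAlH4 in THF should give [5-(1,3-dioxolan-2-yl)-2-methoxyphenyl]methanol F5. MnO2 in CH2Cl2 should give 5-(1,3-dioxolan-2-yl)-2-methoxybenzaldehyde F6. The Ohira–Bestmann reagent with K2CO3 in MeOH should give 2-(3-ethynyl-4-methoxyphenyl)-1,3-dioxolane F7.
- **Return:** n-BuLi (1 equiv, THF, −78 °C) gives lithium [5-(1,3-dioxolan-2-yl)-2-methoxyphenyl]acetylide F8. Treatment with t-BuOOLi (from t-BuOOH and LiN(SiMe3)2, −78 → 0 °C) transfers oxygen to give 4, and TIPSOTf then gives 5.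

Step 6.
- **Risk:** Lithiation on ring B (next to the methoxy group or the acetal) or at the acetal C–H may compete with lithiation at C4a. Enolisation of the Weinreb amide by the hindered aryllithium may simply return protonated starting ether.
- **Fallback:** The carbon is installed by a phenol-directed electrophilic reaction. The fallback sets out from 12 and comes back at 15.
- **Formylation and protection:** Casnati–Skattebøl ortho-formylation (MgCl2, Et3N, paraformaldehyde, MeCN, reflux) can only strike C4a and should give 3-[5-(1,3-dioxolan-2-yl)-2-methoxyphenyl]-2-hydroxy-6-isopropoxy-4-(triisopropylsilyloxy)benzaldehyde F9. MOMCl and NaH in DMF should give 3-[5-(1,3-dioxolan-2-yl)-2-methoxyphenyl]-6-isopropoxy-2-(methoxymethoxy)-4-(triisopropylsilyloxy)benzaldehyde F10.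
- **Return:** MeMgBr in THF should give racemic 1-{3-[5-(1,3-dioxolan-2-yl)-2-methoxyphenyl]-6-isopropoxy-2-(methoxymethoxy)-4-(triisopropylsilyloxy)phenyl}ethan-1-ol F11. Dess–Martin periodinane then gives 15.

Further compounds
F1 | step 4 | 1-(2-hydroxy-3-iodo-4,6-diisopropoxyphenyl)ethan-1-one | CC(=O)c1c(O)c(I)c(OC(C)C)cc1OC(C)C
F2 | step 4 | 1-[3-iodo-4,6-diisopropoxy-2-(methoxymethoxy)phenyl]ethan-1-one | CC(=O)c1c(OCOC)c(I)c(OC(C)C)cc1OC(C)C
F3 | step 4 | 2-(3-bromo-4-methoxyphenyl)-1,3-dioxolane | COc1ccc(cc1Br)C1OCCO1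
F4 | step 4 | 2-[4-methoxy-3-(4,4,5,5-tetramethyl-1,3,2-dioxaborolan-2-yl)phenyl]-1,3-dioxolane | COc1ccc(cc1B1OC(C)(C)C(C)(C)O1)C1OCCO1
F5 | step 2 | [5-(1,3-dioxolan-2-yl)-2-methoxyphenyl]methanol | OCc1cc(C2OCCO2)ccc1OC
F6 | step 2 | 5-(1,3-dioxolan-2-yl)-2-methoxybenzaldehyde | O=Cc1cc(C2OCCO2)ccc1OC
F7 | step 2 | 2-(3-ethynyl-4-methoxyphenyl)-1,3-dioxolane | C#Cc1cc(C2OCCO2)ccc1OC
F8 | step 2 | lithium [5-(1,3-dioxolan-2-yl)-2-methoxyphenyl]acetylide | [Li]C#Cc1cc(C2OCCO2)ccc1OC
F9 | step 6 | 3-[5-(1,3-dioxolan-2-yl)-2-methoxyphenyl]-2-hydroxy-6-isopropoxy-4-(triisopropylsilyloxy)benzaldehyde | O=Cc1c(O)c(-c2cc(C3OCCO3)ccc2OC)c(O[Si](C(C)C)(C(C)C)C(C)C)cc1OC(C)C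
F10 | step 6 | 3-[5-(1,3-dioxolan-2-yl)-2-methoxyphenyl]-6-isopropoxy-2-(methoxymethoxy)-4-(triisopropylsilyloxy)benzaldehyde | O=Cc1c(OCOC)c(-c2cc(C3OCCO3)ccc2OC)c(O[Si](C(C)C)(C(C)C)C(C)C)cc1OC(C)C
F11 | step 6 | racemic 1-{3-[5-(1,3-dioxolan-2-yl)-2-methoxyphenyl]-6-isopropoxy-2-(methoxymethoxy)-4-(triisopropylsilyloxy)phenyl}ethan-1-ol | CC(O)c1c(OCOC)c(-c2cc(C3OCCO3)ccc2OC)c(O[Si](C(C)C)(C(C)C)C(C)C)cc1OC(C)C
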